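The route rests on cutting the quinone ring at C1–C8a and C2–C3. C1(=O)–C2(CH3) is read as a methylketene and the unsubstituted benzo ring (free C8a–H) as the partner of a six-electron ring closure. The precursor is open-chain: a 2-diazopropanoyl group (C1, C2, CH3) on a vinyl carbon (future C3) that already carries the complete C45 chain and a benzylidene group (future C4 and benzo ring). On irradiation a Wolff shift moves the vinyl carbon onto the diazo carbon (C2–C3) and the dienylketene closes onto the phenyl ring (C1–C8a) to give the 1-naphthol; oxygenation of the free C4–H then gives the quinone.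

Key step: step 16

Remark: ring atoms are numbered as in naphthalene-1,4-dione (C2 bears CH3, C3 the chain) and chain atoms C1' to C36' from the ring. "C45 chain" means the (2E,7R,11S,14E,18E,22E,26E,31S)-3,7,11,15,19,23,27,31,35-nonamethylhexatriaconta-2,14,18,22,26,34-hexaen-1-yl group.
Assumption: the halide building blocks are bought as single isomers. Centres that a later step destroys are formed as mixtures and carry no descriptor in the SMILES.

Step 1
Reactants: 1 (4-bromobut-1-yn-1-yl)trimethylsilane; 2 (R)-1-bromo-3-chloro-2-methylpropane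
Product: 4 (S)-(7-chloro-6-methylhept-1-yn-1-yl)trimethylsilane, via bromo[4-(trimethylsilyl)but-3-yn-1-yl]magnesium 3 (not isolated)
Conditions: Mg, THF, 20–40 °C; then 2, Li2CuCl4 (3 mol %), THF, −10 to 0 °C
Reagents that add atoms: none
Why: copper-catalysed Grignard alkyl–alkyl cross-coupling should take place at the C–Br bond only, the C–Cl bond being inert here; the stereocentre of 2 (future C7') is a spectator.

Step 2
Reactants: 4 (S)-(7-chloro-6-methylhept-1-yn-1-yl)trimethylsilane; 5 (R)-citronellyl bromide, (6R)-8-bromo-2,6-dimethyloct-2-ene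
Product: 7 trimethyl[(6R,10S)-6,10,14-trimethylpentadec-13-en-1-yn-1-yl]silane, via chloro[(2S)-2-methyl-7-(trimethylsilyl)hept-6-yn-1-yl]magnesium 6 (not isolated)
Conditions: Mg (iodine-activated), THF, 65 °C; then 5, Li2CuCl4 (3 mol %), NMP, THF, 0–20 °C
Reagents that add atoms: none
Why: a second copper-catalysed Grignard cross-coupling, now with the chloride of 4 as Grignard donor and primary bromide 5 as acceptor, should join C8' to C9'; both pool-derived centres (future C7' and C11') are untouched.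

Step 3
Reactants: 7 trimethyl[(6R,10S)-6,10,14-trimethylpentadec-13-en-1-yn-1-yl]silane
Product: 8 (2E,6S,10R)-2,6,10-trimethyl-15-(trimethylsilyl)pentadec-2-en-14-yn-1-ol
Conditions: SeO2 (0.3 equiv), t-BuOOH, salicylic acid (0.1 equiv), CH2Cl2, 20 °C
Reagents that add atoms: tert-butyl hydroperoxide CC(C)(C)OO
Why: Riley allylic oxidation (ene reaction, then [2,3]-shift) should attack the (E)-methyl of the only trisubstituted alkene and give the (E)-allylic alcohol; the silylalkyne is inert.

Step 4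
Reactants: 8 (2E,6S,10R)-2,6,10-trimethyl-15-(trimethylsilyl)pentadec-2-en-14-yn-1-ol
Product: 9 [(6R,10S,13E)-15-bromo-6,10,14-trimethylpentadec-13-en-1-yn-1-yl]trimethylsilane
Conditions: CBr4, PPh3, CH2Cl2, 0 °C
Reagents that add atoms: carbon tetrabromide BrC(Br)(Br)Br
Why: Appel bromination of a primary allylic alcohol under neutral conditions should keep the (E)-geometry and avoid allylic transposition.

Step 5
Reactants: 10 (2E,6E)-farnesyl bromide, (2E,6E)-1-bromo-3,7,11-trimethyldodeca-2,6,10-triene; 11 sodium benzenesulfinate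
Product: 12 (2E,6E)-farnesyl phenyl sulfone
Conditions: DMF, 20 °C
Reagents that add atoms: none
Why: SN2 S-alkylation of sulfinate by the primary allylic bromide should give the allylic sulfone with both (E)-alkenes intact.

Step 6
Reactants: 12 (2E,6E)-farnesyl phenyl sulfone
Product: 13 (2E,6E,10E)-2,6,10-trimethyl-12-(phenylsulfonyl)dodeca-2,6,10-trien-1-ol
Conditions: SeO2 (0.3 equiv), t-BuOOH, salicylic acid (0.1 equiv), CH2Cl2, 20 °C
Reagents that add atoms: tert-butyl hydroperoxide CC(C)(C)OO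
Why: Riley allylic oxidation should prefer the (E)-methyl of the terminal isopropylidene group over the internal alkene and the alkene deactivated by the sulfonylmethyl group.

Step 7
Reactants: 13 (2E,6E,10E)-2,6,10-trimethyl-12-(phenylsulfonyl)dodeca-2,6,10-trien-1-ol; 9 [(6R,10S,13E)-15-bromo-6,10,14-trimethylpentadec-13-en-1-yn-1-yl]trimethylsilane
Product: 15 (2E,6E,10E,14E,18S,22R)-2,6,10,14,18,22-hexamethyl-12-(phenylsulfonyl)-27-(trimethylsilyl)heptacosa-2,6,10,14-tetraen-26-yn-1-ol, via dilithio derivative of the hydroxy sulfone 14 (not isolated)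
Conditions: n-BuLi (2.1 equiv), THF/DMPU, −78 °C; then 9, −78 to −20 °C; H2O
Reagents that add atoms: none
Why: Biellmann coupling, in which the α-sulfonyl carbanion of the alkoxide dianion should alkylate the primary allylic bromide by SN2 and join C16' to C17' with the flanking (E)-alkenes untouched; the sulfonyl-bearing centre forms as a mixture and is erased in step 8.

Step 8
Reactants: 15 (2E,6E,10E,14E,18S,22R)-2,6,10,14,18,22-hexamethyl-12-(phenylsulfonyl)-27-(trimethylsilyl)heptacosa-2,6,10,14-tetraen-26-yn-1-ol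
Product: 16 (2E,6E,10E,14E,18S,22R)-2,6,10,14,18,22-hexamethyl-27-(trimethylsilyl)heptacosa-2,6,10,14-tetraen-26-yn-1-ol
Conditions: LiBHEt3, PdCl2(dppp) (5 mol %), THF, 0 °C; H2O
Reagents that add atoms: none
Why: palladium-catalysed hydride desulfonylation of the allylic sulfone should deliver hydride to the sulfonyl-bearing terminus of the allylpalladium intermediate, keeping position and (E)-geometry of the C18'=C19' alkene.

Step 9
Reactants: 16 (2E,6E,10E,14E,18S,22R)-2,6,10,14,18,22-hexamethyl-27-(trimethylsilyl)heptacosa-2,6,10,14-tetraen-26-yn-1-ol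
Product: 17 [(6R,10S,13E,17E,21E,25E)-27-bromo-6,10,14,18,22,26-hexamethylheptacosa-13,17,21,25-tetraen-1-yn-1-yl]trimethylsilane
Conditions: CBr4, PPh3, CH2Cl2, 0 °C
Reagents that add atoms: carbon tetrabromide BrC(Br)(Br)Br
Why: Appel bromination of the primary allylic alcohol should proceed without alkene isomerisation.

Step 10
Reactants: 17 [(6R,10S,13E,17E,21E,25E)-27-bromo-6,10,14,18,22,26-hexamethylheptacosa-13,17,21,25-tetraen-1-yn-1-yl]trimethylsilane; 5 (R)-citronellyl bromide
Product: 19 trimethyl[(6R,10S,13E,17E,21E,25E,30S)-6,10,14,18,22,26,30,34-octamethylpentatriaconta-13,17,21,25,33-pentaen-1-yn-1-yl]silane, via bromo[(3R)-3,7-dimethyloct-6-en-1-yl]magnesium 18 (not isolated)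
Conditions: Mg, THF, 20–40 °C; then 17, Li2CuCl4 (3 mol %), THF, −78 to −20 °C
Reagents that add atoms: none
Why: copper-catalysed coupling of a primary Grignard reagent with a primary allylic bromide in THF should favour direct (α) substitution and keep the (E)-alkene; the C31' centre comes unchanged from 5.

Step 11
Reactants: 19 trimethyl[(6R,10S,13E,17E,21E,25E,30S)-6,10,14,18,22,26,30,34-octamethylpentatriaconta-13,17,21,25,33-pentaen-1-yn-1-yl]silane
Product: 20 (6R,10S,13E,17E,21E,25E,30S)-6,10,14,18,22,26,30,34-octamethylpentatriaconta-13,17,21,25,33-pentaen-1-yne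
Conditions: K2CO3 (cat.), MeOH/THF, 20 °C
Reagents that add atoms: none
Why: base-catalysed methanolysis of the C(sp)–Si bond should free the terminal alkyne needed for carboalumination.

Step 12
Reactants: 21 benzaldehyde; 22 pent-1-en-3-one
Product: 23 2-[hydroxy(phenyl)methyl]pent-1-en-3-one (racemic)
Conditions: DABCO (0.3 equiv), THF, 20 °C
Reagents that add atoms: none
Why: Morita–Baylis–Hillman reaction of the vinyl ketone with the aldehyde; the carbinol centre is racemic and is destroyed in step 14.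

Step 13
Reactants: 23 2-[hydroxy(phenyl)methyl]pent-1-en-3-one
Product: 24 2-methylidene-3-oxo-1-phenylpentyl acetate (racemic)
Conditions: Ac2O, pyridine, DMAP (cat.), CH2Cl2, 0 °C
Reagents that add atoms: acetic anhydride CC(=O)OC(C)=O
Why: acylation turns the secondary allylic alcohol into an allylic electrophile.

Step 14
Reactants: 20 (6R,10S,13E,17E,21E,25E,30S)-6,10,14,18,22,26,30,34-octamethylpentatriaconta-13,17,21,25,33-pentaen-1-yne; 24 2-methylidene-3-oxo-1-phenylpentyl acetate
Product: 26 (4E,6E,11R,15S,18E,22E,26E,30E,35S)-4-benzylidene-7,11,15,19,23,27,31,35,39-nonamethyltetraconta-6,18,22,26,30,38-hexaen-3-one, via (E)-alkenyldimethylalane 25 (not isolated)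
Conditions: Me3Al, Cp2ZrCl2 (0.25 equiv), CH2Cl2, 0–20 °C; excess Me3Al removed in vacuo; then 24, Pd(PPh3)4 (5 mol %), THF, 20 °C; aqueous work-up
Reagents that add atoms: trimethylaluminium C[Al](C)C
Why: Negishi carboalumination adds methyl and aluminium cis across the terminal alkyne and so sets the C2'=C3' (E)-alkene, and palladium-catalysed alkenyl–allyl coupling of the alane with the allylic acetate should form C1'–C2' at the less hindered allyl terminus to give the benzylidene enone (either benzylidene isomer is usable).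

Step 15
Reactants: 26 (4E,6E,11R,15S,18E,22E,26E,30E,35S)-4-benzylidene-7,11,15,19,23,27,31,35,39-nonamethyltetraconta-6,18,22,26,30,38-hexaen-3-one
Product: 28 (4E,6E,11R,15S,18E,22E,26E,30E,35S)-4-benzylidene-2-diazo-7,11,15,19,23,27,31,35,39-nonamethyltetraconta-6,18,22,26,30,38-hexaen-3-one, via 2-trifluoroacetyl ketone 27 (not isolated)
Conditions: LiN(SiMe3)2, THF, −78 °C; CF3CO2CH2CF3; aq. HCl; then 4-acetamidobenzenesulfonyl azide, Et3N, H2O (1 equiv), MeCN, 20 °C
Reagents that add atoms: 4-acetamidobenzenesulfonyl azide CC(=O)Nc1ccc(cc1)S(=O)(=O)N=[N+]=[N-]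
Why: detrifluoroacetylative Regitz diazo transfer, in which enolisation is possible only at the ethyl CH2 (the other α-carbon is sp2), Claisen trifluoroacetylation activates that position and the sulfonyl azide should transfer N2 with loss of the trifluoroacetyl group.

Step 16
Reactants: 28 (4E,6E,11R,15S,18E,22E,26E,30E,35S)-4-benzylidene-2-diazo-7,11,15,19,23,27,31,35,39-nonamethyltetraconta-6,18,22,26,30,38-hexaen-3-one
Product: 33 2-methyl-3-(C45 chain)naphthalen-1-ol, via phenyl-trans dienylketene 29 (not isolated), via 4-phenylcyclobutenone 30 (not isolated), via phenyl-cis dienylketene 31 (not isolated), via 8aH-naphthalen-1-one 32 (not isolated)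
Conditions: hν (365 nm), degassed ClCH2CH2Cl (0.005 M), 20 °C; then 80 °C in the dark
Reagents that add atoms: none
Why: Excitation of the diazo ketone should expel N2 with a Wolff 1,2-shift of the vinyl carbon C3 from the carbonyl carbon to the diazo carbon (new C2–C3 bond), giving ketene 29 in which O=C1=C2(CH3) is already the C1/C2 unit of the quinone. Ketene 29, formed with phenyl trans to the ketene carbon, should close by a four-electron conrotatory electrocyclization to cyclobutenone 30, which reopens on warming in both senses; isomer 31 with phenyl cis then undergoes a thermal disrotatory six-electron electrocyclization in which C1 bonds to the ortho carbon of the phenyl ring (new C1–C8a bond, the only ring that stays closed), and tautomerization of dienone 32 restores the benzo ring. The closest known reaction types are the photochemical Wolff generation of vinylketenes in the Danheiser benzannulation and the dienylketene closure of 4-arylcyclobutenones in the Moore cyclization. No stereocentre is formed. The step needs vinyl migration to outrun 1,2-hydride shift from the methyl group and addition of the carbene or ketene to the C2'=C3' alkene, which the high migratory aptitude of an sp2 carbon, direct metal-free photolysis and high dilution should secure; regiochemistry is not an issue because the two phenyl ortho positions are equivalent.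

Step 17
Reactants: 33 2-methyl-3-(C45 chain)naphthalen-1-ol
Product: 34 2-methyl-3-[(2E,7R,11S,14E,18E,22E,26E,31S)-3,7,11,15,19,23,27,31,35-nonamethylhexatriaconta-2,14,18,22,26,34-hexaen-1-yl]naphthalene-1,4-dione
Conditions: Co(salen) (10 mol %), O2 (1 atm), DMF/THF, 20 °C
Reagents that add atoms: dioxygen O=O
Why: cobalt–salen-catalysed aerobic oxidation of a phenol with a free para position should give the para-quinone at C4; C2 is blocked by methyl and the isolated alkenes are not attacked.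

Compound list
1 | (4-bromobut-1-yn-1-yl)trimethylsilane | C[Si](C)(C)C#CCCBr | starting material
2 | (R)-1-bromo-3-chloro-2-methylpropane | ClC[C@@H](C)CBr | starting material
3 | bromo[4-(trimethylsilyl)but-3-yn-1-yl]magnesium (formed in situ) | Br[Mg]CCC#C[Si](C)(C)C | intermediate
4 | (S)-(7-chloro-6-methylhept-1-yn-1-yl)trimethylsilane | ClC[C@@H](C)CCCC#C[Si](C)(C)C | intermediate
5 | (R)-citronellyl bromide, (6R)-8-bromo-2,6-dimethyloct-2-ene | CC(C)=CCC[C@@H](C)CCBr | starting material
6 | chloro[(2S)-2-methyl-7-(trimethylsilyl)hept-6-yn-1-yl]magnesium (formed in situ) | Cl[Mg]C[C@@H](C)CCCC#C[Si](C)(C)C | intermediate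
7 | trimethyl[(6R,10S)-6,10,14-trimethylpentadec-13-en-1-yn-1-yl]silane | CC(C)=CCC[C@@H](C)CCC[C@@H](C)CCCC#C[Si](C)(C)C | intermediate
8 | (2E,6S,10R)-2,6,10-trimethyl-15-(trimethylsilyl)pentadec-2-en-14-yn-1-ol | OC/C(C)=C/CC[C@@H](C)CCC[C@@H](C)CCCC#C[Si](C)(C)C | intermediate
9 | [(6R,10S,13E)-15-bromo-6,10,14-trimethylpentadec-13-en-1-yn-1-yl]trimethylsilane | BrC/C(C)=C/CC[C@@H](C)CCC[C@@H](C)CCCC#C[Si](C)(C)C | intermediate
10 | (2E,6E)-farnesyl bromide | CC(C)=CCC/C(C)=C/CC/C(C)=C/CBr | starting material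
11 | sodium benzenesulfinate | [Na+].[O-]S(=O)c1ccccc1 | starting material
12 | (2E,6E)-farnesyl phenyl sulfone | CC(C)=CCC/C(C)=C/CC/C(C)=C/CS(=O)(=O)c1ccccc1 | intermediate
13 | (2E,6E,10E)-2,6,10-trimethyl-12-(phenylsulfonyl)dodeca-2,6,10-trien-1-ol | OC/C(C)=C/CC/C(C)=C/CC/C(C)=C/CS(=O)(=O)c1ccccc1 | intermediate
14 | O,C12-dilithio derivative of 13 (formed in situ) | [Li]OC/C(C)=C/CC/C(C)=C/CC/C(C)=C/C([Li])S(=O)(=O)c1ccccc1 | intermediate
15 | (2E,6E,10E,14E,18S,22R)-2,6,10,14,18,22-hexamethyl-12-(phenylsulfonyl)-27-(trimethylsilyl)heptacosa-2,6,10,14-tetraen-26-yn-1-ol (both C12 epimers) | OC/C(C)=C/CC/C(C)=C/CC/C(C)=C/C(S(=O)(=O)c1ccccc1)C/C(C)=C/CC[C@@H](C)CCC[C@@H](C)CCCC#C[Si](C)(C)C | intermediate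
16 | (2E,6E,10E,14E,18S,22R)-2,6,10,14,18,22-hexamethyl-27-(trimethylsilyl)heptacosa-2,6,10,14-tetraen-26-yn-1-ol | OC/C(C)=C/CC/C(C)=C/CC/C(C)=C/CC/C(C)=C/CC[C@@H](C)CCC[C@@H](C)CCCC#C[Si](C)(C)C | intermediate
17 | [(6R,10S,13E,17E,21E,25E)-27-bromo-6,10,14,18,22,26-hexamethylheptacosa-13,17,21,25-tetraen-1-yn-1-yl]trimethylsilane | BrC/C(C)=C/CC/C(C)=C/CC/C(C)=C/CC/C(C)=C/CC[C@@H](C)CCC[C@@H](C)CCCC#C[Si](C)(C)C | intermediate
18 | bromo[(3R)-3,7-dimethyloct-6-en-1-yl]magnesium (formed in situ) | CC(C)=CCC[C@@H](C)CC[Mg]Br | intermediate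
19 | trimethyl[(6R,10S,13E,17E,21E,25E,30S)-6,10,14,18,22,26,30,34-octamethylpentatriaconta-13,17,21,25,33-pentaen-1-yn-1-yl]silane | CC(C)=CCC[C@@H](C)CCC/C(C)=C/CC/C(C)=C/CC/C(C)=C/CC/C(C)=C/CC[C@@H](C)CCC[C@@H](C)CCCC#C[Si](C)(C)C | intermediate
20 | (6R,10S,13E,17E,21E,25E,30S)-6,10,14,18,22,26,30,34-octamethylpentatriaconta-13,17,21,25,33-pentaen-1-yne | CC(C)=CCC[C@@H](C)CCC/C(C)=C/CC/C(C)=C/CC/C(C)=C/CC/C(C)=C/CC[C@@H](C)CCC[C@@H](C)CCCC#C | intermediate
21 | benzaldehyde | O=Cc1ccccc1 | starting material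
22 | pent-1-en-3-one (ethyl vinyl ketone) | CCC(=O)C=C | starting material
23 | 2-[hydroxy(phenyl)methyl]pent-1-en-3-one (racemic) | CCC(=O)C(=C)C(O)c1ccccc1 | intermediate
24 | 2-methylidene-3-oxo-1-phenylpentyl acetate (racemic) | CCC(=O)C(=C)C(OC(C)=O)c1ccccc1 | intermediate
25 | dimethyl[(1E,6R,10S,13E,17E,21E,25E,30S)-2,6,10,14,18,22,26,30,34-nonamethylpentatriaconta-1,13,17,21,25,33-hexaen-1-yl]alumane (formed in situ) | CC(C)=CCC[C@@H](C)CCC/C(C)=C/CC/C(C)=C/CC/C(C)=C/CC/C(C)=C/CC[C@@H](C)CCC[C@@H](C)CCC/C(C)=C/[Al](C)C | intermediate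
26 | (4E,6E,11R,15S,18E,22E,26E,30E,35S)-4-benzylidene-7,11,15,19,23,27,31,35,39-nonamethyltetraconta-6,18,22,26,30,38-hexaen-3-one | CC(C)=CCC[C@@H](C)CCC/C(C)=C/CC/C(C)=C/CC/C(C)=C/CC/C(C)=C/CC[C@@H](C)CCC[C@@H](C)CCC/C(C)=C/C/C(C(=O)CC)=C\c1ccccc1 | intermediate
27 | 2-(trifluoroacetyl) derivative of 26 (formed in situ, both C2 epimers) | CC(C)=CCC[C@@H](C)CCC/C(C)=C/CC/C(C)=C/CC/C(C)=C/CC/C(C)=C/CC[C@@H](C)CCC[C@@H](C)CCC/C(C)=C/C/C(C(=O)C(C)C(=O)C(F)(F)F)=C\c1ccccc1 | intermediate
28 | (4E,6E,11R,15S,18E,22E,26E,30E,35S)-4-benzylidene-2-diazo-7,11,15,19,23,27,31,35,39-nonamethyltetraconta-6,18,22,26,30,38-hexaen-3-one | CC(C)=CCC[C@@H](C)CCC/C(C)=C/CC/C(C)=C/CC/C(C)=C/CC/C(C)=C/CC[C@@H](C)CCC[C@@H](C)CCC/C(C)=C/C/C(C(=O)C(C)=[N+]=[N-])=C\c1ccccc1 | intermediate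
29 | dienylketene O=C=C(CH3)–C(CH2–chain)=CHPh, phenyl trans to the ketene carbon (formed in situ) | CC(C)=CCC[C@@H](C)CCC/C(C)=C/CC/C(C)=C/CC/C(C)=C/CC/C(C)=C/CC[C@@H](C)CCC[C@@H](C)CCC/C(C)=C/C/C(C(C)=C=O)=C\c1ccccc1 | intermediate
30 | 2-methyl-3-(C45 chain)-4-phenylcyclobut-2-en-1-one (formed in situ, both C4 epimers) | CC(C)=CCC[C@@H](C)CCC/C(C)=C/CC/C(C)=C/CC/C(C)=C/CC/C(C)=C/CC[C@@H](C)CCC[C@@H](C)CCC/C(C)=C/CC1=C(C)C(=O)C1c1ccccc1 | intermediate
31 | dienylketene O=C=C(CH3)–C(CH2–chain)=CHPh, phenyl cis to the ketene carbon (formed in situ) | CC(C)=CCC[C@@H](C)CCC/C(C)=C/CC/C(C)=C/CC/C(C)=C/CC/C(C)=C/CC[C@@H](C)CCC[C@@H](C)CCC/C(C)=C/C/C(C(C)=C=O)=C/c1ccccc1 | intermediate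
32 | 2-methyl-3-(C45 chain)-8aH-naphthalen-1-one (formed in situ, both C8a epimers) | CC(C)=CCC[C@@H](C)CCC/C(C)=C/CC/C(C)=C/CC/C(C)=C/CC/C(C)=C/CC[C@@H](C)CCC[C@@H](C)CCC/C(C)=C/CC1=C(C)C(=O)C2C=CC=CC2=C1 | intermediate
33 | 2-methyl-3-[(2E,7R,11S,14E,18E,22E,26E,31S)-3,7,11,15,19,23,27,31,35-nonamethylhexatriaconta-2,14,18,22,26,34-hexaen-1-yl]naphthalen-1-ol | CC(C)=CCC[C@@H](C)CCC/C(C)=C/CC/C(C)=C/CC/C(C)=C/CC/C(C)=C/CC[C@@H](C)CCC[C@@H](C)CCC/C(C)=C/Cc1cc2ccccc2c(O)c1C | intermediate
34 | 2-methyl-3-[(2E,7R,11S,14E,18E,22E,26E,31S)-3,7,11,15,19,23,27,31,35-nonamethylhexatriaconta-2,14,18,22,26,34-hexaen-1-yl]naphthalene-1,4-dione | CC(C)=CCC[C@@H](C)CCC/C(C)=C/CC/C(C)=C/CC/C(C)=C/CC/C(C)=C/CC[C@@H](C)CCC[C@@H](C)CCC/C(C)=C/CC1=C(C)C(=O)c2ccccc2C1=O | target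

Total step count: 17. Longest linear sequence: 13 steps (1–4, 7–11, 14–17).

Steps most likely to fail

1. Step 16. After loss of nitrogen the reactive intermediates may be diverted before the ring closes: hydride shift from the methyl group or addition to the nearby C2'=C3' alkene at the carbene stage, ketene dimerisation while the phenyl-trans isomer waits to pass through the cyclobutenone, or photodegradation of the naphthol. The fallback sets out from alkyne 20 and comes back to the route at 34. Commercial 2-methylnaphthalene-1,4-dione is chloromethylated (aqueous formaldehyde, HCl gas, AcOH) to 2-(chloromethyl)-3-methylnaphthalene-1,4-dione F1. Alane 25, made from 20 as in the first stage of step 14, is then coupled with F1 under nickel catalysis (NiCl2(PPh3)2 reduced by n-BuLi to zerovalent nickel, THF, −20 to 20 °C), a known alkenylalane–chloromethylquinone coupling that keeps the (E)-alkene and gives 34 directly.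

2. Step 14. The alane may add to the ketone carbonyl, transfer methyl instead of the alkenyl group, or the allylpalladium intermediate may couple at its benzylic terminus. The fallback sets out from 20 (through alane 25) and comes back at 26. The alane is converted to its ate complex (n-BuLi) and trapped with paraformaldehyde to give the C45 allylic alcohol (2E,7R,11S,14E,18E,22E,26E,31S)-3,7,11,15,19,23,27,31,35-nonamethylhexatriaconta-2,14,18,22,26,34-hexaen-1-ol F2. Appel bromination (CBr4, PPh3) gives the allylic bromide F3. Commercial diethyl (2-oxobutyl)phosphonate is alkylated with F3 (NaH, THF) to the α-alkylated β-ketophosphonate F4. Horner–Wadsworth–Emmons reaction of F4 with benzaldehyde 21 (NaH, THF, 65 °C) then gives enone 26.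

3. Step 10. The organocopper intermediate may attack the 2-methylallyl-type bromide at the γ-carbon (SN2'), giving the branched isomer and destroying the C26'=C27' alkene. The fallback sets out from 5 and 17 and comes back at 19. Bromide 5 and sulfinate 11 (DMF) give (R)-citronellyl phenyl sulfone F5. Its α-lithio derivative (n-BuLi, THF, −78 °C) is alkylated by 17, a clean SN2 process, to the C29' sulfone F6. Reductive desulfonylation (Na(Hg), Na2HPO4, MeOH/THF, −20 °C) then gives 19.

Further compounds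
F1 | step 16 | 2-(chloromethyl)-3-methylnaphthalene-1,4-dione | O=C1C(C)=C(CCl)C(=O)c2ccccc12
F2 | step 14 | (2E,7R,11S,14E,18E,22E,26E,31S)-3,7,11,15,19,23,27,31,35-nonamethylhexatriaconta-2,14,18,22,26,34-hexaen-1-ol | CC(C)=CCC[C@@H](C)CCC/C(C)=C/CC/C(C)=C/CC/C(C)=C/CC/C(C)=C/CC[C@@H](C)CCC[C@@H](C)CCC/C(C)=C/CO
F3 | step 14 | (2E,7R,11S,14E,18E,22E,26E,31S)-1-bromo-3,7,11,15,19,23,27,31,35-nonamethylhexatriaconta-2,14,18,22,26,34-hexaene | CC(C)=CCC[C@@H](C)CCC/C(C)=C/CC/C(C)=C/CC/C(C)=C/CC/C(C)=C/CC[C@@H](C)CCC[C@@H](C)CCC/C(C)=C/CBr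
F4 | step 14 | diethyl [1-(C45 chain)-2-oxobutyl]phosphonate (both epimers at the phosphorus-bearing carbon) | CC(C)=CCC[C@@H](C)CCC/C(C)=C/CC/C(C)=C/CC/C(C)=C/CC/C(C)=C/CC[C@@H](C)CCC[C@@H](C)CCC/C(C)=C/CC(C(=O)CC)P(=O)(OCC)OCC
F5 | step 10 | [(3R)-3,7-dimethyloct-6-en-1-yl]sulfonylbenzene | CC(C)=CCC[C@@H](C)CCS(=O)(=O)c1ccccc1
F6 | step 10 | C29' phenyl sulfone of 19 (both epimers at the sulfonyl carbon) | CC(C)=CCC[C@@H](C)CC(S(=O)(=O)c1ccccc1)C/C(C)=C/CC/C(C)=C/CC/C(C)=C/CC/C(C)=C/CC[C@@H](C)CCC[C@@H](C)CCCC#C[Si](C)(C)C
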